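The runs were computed on assumed constants.

Looking to late times, the spring flask can stop when its substrates are gone or when its partner is gone. Each product takes one partner, and the 40.0 mM of solid reagent covers the left-handed substrate and right-handed substrate together twice over. The homo dimer on the list of suspects may still take partner away. The dusk run, with 20 mM of each substrate, had put 11.9 mM of partner into its products by 5.00 d; its readings do not tell what went to the homo dimer, so they give no balance of the 40 mM of solid reagent. Its products together still rose from 23.9% at 4.00 d to 29.8% at 5.00 d, so for this time we ask how fast the flask moves, not where it ends.

| flask | left-handed substrate | right-handed substrate | solid reagent | free catalyst | racemization catalyst | remark | time |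
|---|---|---|---|---|---|---|---|
| spring | 10 mM | 10 mM | 40 mM | 0.25 mM | 100 µM | the very flask that is asked about, followed so far |  |
| dusk | 20 mM | 20 mM | 40 mM | 0.25 mM | 100 µM | run made earlier |  |
| flask | 10 mM | 10 mM | 40.0 mM | 0.25 mM | 100 µM |  | 5.0 d |

- spring (time / h: left-handed product / %, right-handed product / %): 8.00: 1.6, 0; 15.0: 4.3, 0.9; 25.0: 5.1, 2.6; 30.0: 6.2, 1.8; 40.0: 7.5, 4.8; 50.0: 9.9, 5.8
- dusk (time / d: left-handed product / %, right-handed product / %): 0.833: 3.5, 1.0; 1.67: 7.0, 2.2; 2.50: 11.5, 5.1; 3.00: 13.4, 5.9; 4.00: 17.6, 6.3; 5.00: 21.7, 8.1

(standard deviation of a reading: 1 percentage point)

- free catalyst is single-handed; left-handed substrate and right-handed substrate are mirror images of each other, charged as a racemate, each of them at the stated concentration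
- as a solid, counted per litre of solution: solid reagent
- the numbers in the tables scatter by 1 percentage point (one standard deviation)
- on the list of suspects stand: solid reagent <-> partner; 2 free catalyst <-> resting dimer; partner + free catalyst + right-handed substrate -> free catalyst + right-handed product; 2 partner -> homo dimer; partner + free catalyst + left-handed substrate -> free catalyst + left-handed product; left-handed substrate + racemization catalyst <-> right-handed substrate + racemization catalyst
- at the start none of the solid reagent is in solution
- an excess is the difference of the two amounts in percent of their sum
- an excess is below zero if the other one leads

1. left-handed product and right-handed product together, in percent of the left-handed substrate and right-handed substrate charged together, at 5.0 d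
2. excess of left-handed product over right-handed product in the product at 5.0 d
3. whether the exchange between left-handed substrate and right-handed substrate keeps pace with the reaction: how far the product's excess at 5.0 d gets from its value without exchange to its value with instant exchange (above 80% keeps pace, below 20% hardly takes part, else lags behind)

Dusk differs from spring in its substrate charge, with the same solid reagent and free catalyst, so we compare the two by percentages. The last dusk reading gives 0.0708 d⁻¹. This is the fractional pace, the logarithm of charged over remaining substrate divided by time, which is constant for a pseudo-first-order reaction. Spring gives 0.0820 d⁻¹, but from a sum of 15.7% with a scatter of 1 percentage point on each term. Doubling the substrate thus did not visibly change the percentage pace, and we trust dusk, which was read at the asked time: our own reckoning is 29.8%, below the forecast's 34%. The dusk excess reads 38.6% at 2.50 d and 45.6% at 5.00 d. Each of these rests on readings with a scatter of 1 point, and the right-handed product stood at 5.1% and 8.1%, so the two excesses are not told apart and say nothing firm about the exchange. We take the later one, from the larger amounts, as our expectation for the excess, above the forecast's 43%, and we have no reckoning of our own on the pace. The forecast says keeps pace: “Exchange therefore probably keeps pace, though the scatter makes this tentative.”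

The spring flask gives 30.6% with excess 47.5%, and the exchange keeps pace, 99.0% of the way.

    solid reagent ⇌ partner, rate k1*(cs1 - [partner]) while solid is left; crystals form when [partner] > cs1 (solubility = 8.30 mM, k = 0.150 h⁻¹)
    2 free catalyst ⇌ resting dimer (K = 9700 M⁻¹, k = 350 M⁻¹ h⁻¹)
    partner + free catalyst + right-handed substrate → free catalyst + right-handed product (k = 2700 M⁻² h⁻¹)
    2 partner → homo dimer (k = 2.40 M⁻¹ h⁻¹)
    partner + free catalyst + left-handed substrate → free catalyst + left-handed product (k = 7600 M⁻² h⁻¹)
    left-handed substrate + racemization catalyst ⇌ right-handed substrate + racemization catalyst, rate k6*[racemization catalyst]*[left-handed substrate] forward; the back reaction follows from the equilibrium constant (k = 8600 M⁻¹ h⁻¹)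

The forecast's 34% would stop fitting if the free catalyst charge moved. The spring flask's result means a fractional pace of 0.0730 d⁻¹, with free catalyst at 0.0906 mM and partner at 6.61 mM; the rest of the catalyst sits in the resting dimer, the resting state. The neighbour flask, charged with 0.42 mM of free catalyst, holds partner at 6.57 mM and free catalyst at 0.124 mM, a rise by a factor 1.37 against 1.68 in the charge. Scaling the pace by the first factor gives 0.0996 d⁻¹, hence 39.2% at 5.0 d, and that neighbour flask gave 38.7%.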